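**Strategy.** Ring B (C1, C2, C3, C4, C4a, C8a; decalin numbering, C1 = ester carbon) is cut across its two opposite bonds, C4a–C8a and C2–C3, into two three-carbon halves that each carry oxygen on the middle carbon; this exploits the 1,4-placement of the two oxygens (C1, C4) in ring B. One half is a C4 ketone (as silyl enol ether) whose α-carbons C4a and C3 are the nucleophiles; the other is a Sharpless-derived epoxy bromide (C1–C8a oxirane, C2–Br). In one flask, BF3 makes the allylsilane carbon C4a open the oxirane at C8a (ring A, quaternary centre, C5 methylidene), then fluoride frees the enolate, which alkylates C2 (ring B). The precursor is an acyclic C15 chain.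

Key step: step 8

Remark: atom labels in the text follow the decalin numbering of the target (C1 ester carbon, C3 isopropyl carbon, C4 carbinol carbon, C4a/C8a ring fusion, C5 methylidene-bearing carbon). Step 8 is a single flask operation: the fluoride is added to the BF3 reaction mixture without work-up. Compounds 1, 7 and 15 are taken as commercial.

Step 1
Reactants: 1 hepta-1,6-diyne
Product: 3 methyl (2E)-3-methyloct-2-en-7-ynoate, via alkenylalane 2 (not isolated)
Conditions: Me3Al, Cp2ZrCl2 (cat.), CH2Cl2, 0 °C to rt, 1 in excess (3 equiv, recovered); then ClCO2Me, 0 °C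
Reagents that add atoms: trimethylaluminium C[Al](C)C; methyl chloroformate COC(=O)Cl
Why: Negishi zirconium-catalysed syn-carboalumination of one terminal alkyne places methyl and aluminium cis, and acylation of the alkenylalane with the chloroformate proceeds with retention, so the (E)-enoate should result.

Step 2
Reactants: 3 methyl (2E)-3-methyloct-2-en-7-ynoate
Product: 4 (2E)-3-methyloct-2-en-7-yn-1-ol
Conditions: DIBAL-H, CH2Cl2, −78 °C; Rochelle salt
Reagents that add atoms: none
Why: DIBAL-H 1,2-reduction of the enoate should give the allylic alcohol without touching the terminal alkyne or the alkene geometry.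

Step 3
Reactants: 4 (2E)-3-methyloct-2-en-7-yn-1-ol
Product: 5 [(2R,3R)-3-methyl-3-(pent-4-yn-1-yl)oxiran-2-yl]methanol
Conditions: Ti(OiPr)4 (cat.), D-(−)-diethyl tartrate (cat.), t-BuOOH, 4 Å MS, CH2Cl2, −20 °C
Reagents that add atoms: tert-butyl hydroperoxide CC(C)(C)OO
Why: Sharpless asymmetric epoxidation of the geraniol-type (E)-allylic alcohol with the D-tartrate ligand should deliver oxygen to the face that gives the (2R,3R)-epoxide, which fixes the future C1 and C8a.

Step 4
Reactants: 5 [(2R,3R)-3-methyl-3-(pent-4-yn-1-yl)oxiran-2-yl]methanol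
Product: 6 (2S,3R)-2-(bromomethyl)-3-methyl-3-(pent-4-yn-1-yl)oxirane
Conditions: CBr4, PPh3, CH2Cl2, 0 °C
Reagents that add atoms: carbon tetrabromide BrC(Br)(Br)Br
Why: Appel bromination converts the primary alcohol into the bromide under neutral conditions that leave the oxirane and its two stereocentres untouched (the descriptor at the CH carbon changes only through CIP priority).

Step 5
Reactants: 6 (2S,3R)-2-(bromomethyl)-3-methyl-3-(pent-4-yn-1-yl)oxirane; 7 3-methylbutanoyl chloride
Product: 8 9-[(2R,3S)-3-(bromomethyl)-2-methyloxiran-2-yl]-2-methylnon-5-yn-4-one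
Conditions: PdCl2(PPh3)2 (cat.), CuI (cat.), i-Pr2NEt, THF, rt
Reagents that add atoms: none
Why: Acyl Sonogashira coupling of the terminal alkyne with the acid chloride should give the ynone under mild conditions, the hindered amine avoiding quaternisation by the primary bromide.

Step 6
Reactants: 8 9-[(2R,3S)-3-(bromomethyl)-2-methyloxiran-2-yl]-2-methylnon-5-yn-4-one
Product: 9 (5E)-9-[(2R,3S)-3-(bromomethyl)-2-methyloxiran-2-yl]-2-methyl-6-[(trimethylsilyl)methyl]non-5-en-4-one
Conditions: (Me3SiCH2)2CuLi (from Me3SiCH2Li, CuI), THF, −78 °C, short time; NH4Cl (aq), −78 °C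
Reagents that add atoms: (trimethylsilyl)methyllithium [Li]C[Si](C)(C)C
Why: Conjugate syn-carbocupration of the ynone and protonation should place the bulky CH2SiMe3 group trans to the acyl group (the isomer that is also favoured thermodynamically), the ynone reacting far faster at −78 °C than the bromide or the oxirane.

Step 7
Reactants: 9 (5E)-9-[(2R,3S)-3-(bromomethyl)-2-methyloxiran-2-yl]-2-methyl-6-[(trimethylsilyl)methyl]non-5-en-4-one
Product: 11 tert-butyl({(3Z,5E)-9-[(2R,3S)-3-(bromomethyl)-2-methyloxiran-2-yl]-2-methyl-6-[(trimethylsilyl)methyl]nona-3,5-dien-4-yl}oxy)dimethylsilane, via lithium enolate 10 (not isolated)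
Conditions: LDA, THF, −78 °C; then TBSCl, DMPU, −78 to −40 °C
Reagents that add atoms: tert-butyldimethylsilyl chloride CC(C)(C)[Si](C)(C)Cl
Why: Kinetic α′-deprotonation of the enone with LDA and O-silylation should give the cross-conjugated (Z)-silyl dienol ether (allylic strain disfavours the E-enolate), which masks the ketone, keeps the allylsilane nucleophilic and stores the second nucleophile.

Step 8
Reactants: 11 tert-butyl({(3Z,5E)-9-[(2R,3S)-3-(bromomethyl)-2-methyloxiran-2-yl]-2-methyl-6-[(trimethylsilyl)methyl]nona-3,5-dien-4-yl}oxy)dimethylsilane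
Product: 14 (2R,4R,4aR,8aS)-4-hydroxy-4a-methyl-8-methylidene-2-(propan-2-yl)octahydronaphthalen-1(2H)-one, via difluoroboryl alkoxide 12 (not isolated), via ammonium enolate 13 (not isolated)
Conditions: BF3·OEt2, CH2Cl2 (high dilution), −78 °C; then BnMe3N+F− (dried, excess), THF, 4 Å MS, −78 to 0 °C; pH 7 buffer
Reagents that add atoms: none
Why: BF3 activates the trisubstituted oxirane, which opens at its tertiary carbon C8a with inversion as the γ-carbon of the allylsilane (C4a) attacks, and the β-silyl cation at C5 collapses to the exocyclic methylene with loss of Me3SiF; fluoride then cleaves the silyl enol ether and carbon C3 of the resulting (Z)-enolate displaces the primary bromide at C2, the C1 oxygen being held as an unreactive fluoroborate. The closest known reaction types are the epoxide-initiated, allylsilane-terminated cation–olefin cyclization (intramolecular Hosomi–Sakurai type) and the regiospecific fluoride-mediated alkylation of a silyl enol ether. Ring A closes 6-endo with respect to the C5=C4a double bond while the breaking oxirane C–O bond stays exocyclic, and ring B closes 6-(enolendo)-exo-tet. C8a is set by inversion of the Sharpless-derived oxirane carbon and C1 is carried through unchanged; C4a is set in a chair-like transition state that keeps the bulky C1 arm equatorial on C8a and, because the C4 arm is cis to the tether on the (E)-alkene, places it axial on C4a, which should give the cis ring fusion; C3 is set in a chair-like alkylation with the isopropyl group equatorial, which is also the more stable, epimerisable configuration. The step needs attack of C4a (not C3 or C5) on the oxirane, secured because only this closure forms a six-membered ring and puts the cation β to silicon, and it needs C- rather than O-alkylation in the second stage, for which the soft bromide leaving group and the perpendicular approach in the six-membered enolendo closure are relied on.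

Step 9
Reactants: 14 (2R,4R,4aR,8aS)-4-hydroxy-4a-methyl-8-methylidene-2-(propan-2-yl)octahydronaphthalen-1(2H)-one; 15 4-methoxybenzoyl chloride
Product: 16 (1R,3R,4aS,8aR)-8a-methyl-5-methylidene-4-oxo-3-(propan-2-yl)decahydronaphthalen-1-yl 4-methoxybenzoate
Conditions: DMAP (cat.), pyridine, CH2Cl2, 0 °C to rt
Reagents that add atoms: none
Why: DMAP-catalysed acylation of the only hydroxyl group (equatorial C1–OH) should give the ester under conditions mild enough to leave the β,γ-unsaturated ketone unisomerised.

Step 10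
Reactants: 16 (1R,3R,4aS,8aR)-8a-methyl-5-methylidene-4-oxo-3-(propan-2-yl)decahydronaphthalen-1-yl 4-methoxybenzoate
Product: 17 (1R,3R,4S,4aS,8aR)-4-hydroxy-8a-methyl-5-methylidene-3-(propan-2-yl)decahydronaphthalen-1-yl 4-methoxybenzoate
Conditions: L-Selectride, THF, −78 °C; NH4Cl (aq)
Reagents that add atoms: none
Why: The bulky hydride should attack the C4 ketone from the equatorial side because the axial trajectory is blocked by the syn-axial C8a methyl group, giving the axial alcohol cis to that methyl group, while the aryl ester is inert at −78 °C.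

**Compound list**

1 | hepta-1,6-diyne | C#CCCCC#C | starting material
2 | dimethyl[(1E)-2-methylhept-1-en-6-yn-1-yl]alumane (formed in situ) | C[Al](C)/C=C(\C)CCCC#C | intermediate
3 | methyl (2E)-3-methyloct-2-en-7-ynoate | COC(=O)/C=C(\C)CCCC#C | intermediate
4 | (2E)-3-methyloct-2-en-7-yn-1-ol | OC/C=C(\C)CCCC#C | intermediate
5 | [(2R,3R)-3-methyl-3-(pent-4-yn-1-yl)oxiran-2-yl]methanol | OC[C@H]1O[C@]1(C)CCCC#C | intermediate
6 | (2S,3R)-2-(bromomethyl)-3-methyl-3-(pent-4-yn-1-yl)oxirane | BrC[C@H]1O[C@]1(C)CCCC#C | intermediate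
7 | 3-methylbutanoyl chloride | CC(C)CC(Cl)=O | starting material
8 | 9-[(2R,3S)-3-(bromomethyl)-2-methyloxiran-2-yl]-2-methylnon-5-yn-4-one | BrC[C@H]1O[C@]1(C)CCCC#CC(=O)CC(C)C | intermediate
9 | (5E)-9-[(2R,3S)-3-(bromomethyl)-2-methyloxiran-2-yl]-2-methyl-6-[(trimethylsilyl)methyl]non-5-en-4-one | BrC[C@H]1O[C@]1(C)CCC/C(C[Si](C)(C)C)=C\C(=O)CC(C)C | intermediate
10 | lithium (3Z,5E)-9-[(2R,3S)-3-(bromomethyl)-2-methyloxiran-2-yl]-2-methyl-6-[(trimethylsilyl)methyl]nona-3,5-dien-4-olate (formed in situ) | BrC[C@H]1O[C@]1(C)CCC/C(C[Si](C)(C)C)=C\C([O-])=C\C(C)C.[Li+] | intermediate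
11 | tert-butyl({(3Z,5E)-9-[(2R,3S)-3-(bromomethyl)-2-methyloxiran-2-yl]-2-methyl-6-[(trimethylsilyl)methyl]nona-3,5-dien-4-yl}oxy)dimethylsilane | BrC[C@H]1O[C@]1(C)CCC/C(C[Si](C)(C)C)=C\C(O[Si](C)(C)C(C)(C)C)=C\C(C)C | intermediate
12 | [(1S)-2-bromo-1-{(1R,2S)-2-[(1Z)-1-{[tert-butyl(dimethyl)silyl]oxy}-3-methylbut-1-en-1-yl]-1-methyl-3-methylidenecyclohexyl}ethoxy]difluoroborane (formed in situ) | C=C1CCC[C@@](C)([C@@H](CBr)OB(F)F)[C@H]1/C(O[Si](C)(C)C(C)(C)C)=C/C(C)C | intermediate
13 | bis(benzyltrimethylammonium) salt of the C3 enolate carrying the C1–O trifluoroborate (formed in situ) | C=C1CCC[C@@](C)([C@@H](CBr)O[B-](F)(F)F)[C@H]1/C([O-])=C/C(C)C.C[N+](C)(C)Cc1ccccc1.C[N+](C)(C)Cc1ccccc1 | intermediate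
14 | (2R,4R,4aR,8aS)-4-hydroxy-4a-methyl-8-methylidene-2-(propan-2-yl)octahydronaphthalen-1(2H)-one | C=C1CCC[C@]2(C)[C@H]1C(=O)[C@@H](C(C)C)C[C@H]2O | intermediate
15 | 4-methoxybenzoyl chloride | COc1ccc(cc1)C(Cl)=O | starting material
16 | (1R,3R,4aS,8aR)-8a-methyl-5-methylidene-4-oxo-3-(propan-2-yl)decahydronaphthalen-1-yl 4-methoxybenzoate | C=C1CCC[C@]2(C)[C@H]1C(=O)[C@@H](C(C)C)C[C@H]2OC(=O)c1ccc(OC)cc1 | intermediate
17 | (1R,3R,4S,4aS,8aR)-4-hydroxy-8a-methyl-5-methylidene-3-(propan-2-yl)decahydronaphthalen-1-yl 4-methoxybenzoate | C=C1CCC[C@]2(C)[C@H]1[C@@H](O)[C@@H](C(C)C)C[C@H]2OC(=O)c1ccc(OC)cc1 | target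

**Totals.** Total step count: 10. Longest linear sequence: 10 steps (1 to 17).

**Steps most likely to fail**

Step 8. The relay between the two ring closures may break down: the silyl enol ether may be lost under BF3, the naked enolate may be protonated or O-alkylated, the exocyclic double bond may migrate into conjugation with the ketone under the basic second stage, or the ring-fusion selectivity of the chair-like closure may be poor. The fallback sets out from 11 and returns at 14, with the two closures separated and isolated. The Lewis-acid stage alone (BF3·OEt2, CH2Cl2, −78 °C) is quenched with aqueous HF in MeCN, which hydrolyses the borate and the silyl enol ether and should give the monocyclic 1-{(1S,2R)-2-[(1S)-2-bromo-1-hydroxyethyl]-2-methyl-6-methylidenecyclohexyl}-3-methylbutan-1-one F1, where the ring-fusion outcome can be checked. Silver(I) oxide in ether closes the bromohydrin to the terminal epoxide 3-methyl-1-{(1S,2R)-2-methyl-6-methylidene-2-[(2S)-oxiran-2-yl]cyclohexyl}butan-1-one F2 under neutral conditions. LDA in THF (−78 to 0 °C) then forms the less hindered kinetic lithium enolate at C3, which opens the oxirane at its primary carbon (Stork-type intramolecular epoxide alkylation) to give 14.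

Step 6. The cuprate may attack the primary bromide or the oxirane in competition with the ynone, and alkene geometry may erode through the allenolate. The fallback sets out from 5 and returns at 9, putting the bromide in only after the conjugate addition. Silylation (TESCl, imidazole) gives triethyl{[(2R,3R)-3-methyl-3-(pent-4-yn-1-yl)oxiran-2-yl]methoxy}silane F3. Acyl Sonogashira coupling with 7 gives 2-methyl-9-[(2R,3R)-2-methyl-3-{[(triethylsilyl)oxy]methyl}oxiran-2-yl]non-5-yn-4-one F4. The same cuprate addition then gives (5E)-2-methyl-9-[(2R,3R)-2-methyl-3-{[(triethylsilyl)oxy]methyl}oxiran-2-yl]-6-[(trimethylsilyl)methyl]non-5-en-4-one F5. Buffered HF·pyridine (pyridine, THF, 0 °C) frees (5E)-9-[(2R,3R)-3-(hydroxymethyl)-2-methyloxiran-2-yl]-2-methyl-6-[(trimethylsilyl)methyl]non-5-en-4-one F6, and Appel bromination (CBr4, PPh3) gives 9.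

Step 10. Facial selectivity of hydride delivery may be poor, with axial attack giving the equatorial C4 alcohol. The fallback sets out from 16 and returns at 17, replacing facial control by SN2 inversion. A small hydride (NaBH4, MeOH, 0 °C) is used deliberately to make the equatorial epimer (1R,3R,4R,4aS,8aR)-4-hydroxy-8a-methyl-5-methylidene-3-(propan-2-yl)decahydronaphthalen-1-yl 4-methoxybenzoate F7. Mitsunobu reaction with chloroacetic acid (PPh3, DIAD, toluene) inverts C4 to (1R,3R,4S,4aS,8aR)-4-[(chloroacetyl)oxy]-8a-methyl-5-methylidene-3-(propan-2-yl)decahydronaphthalen-1-yl 4-methoxybenzoate F8. Selective methanolysis of the chloroacetate (K2CO3 cat., MeOH, 0 °C) then gives 17.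

**Further compounds**

F1 | step 8 | 1-{(1S,2R)-2-[(1S)-2-bromo-1-hydroxyethyl]-2-methyl-6-methylidenecyclohexyl}-3-methylbutan-1-one | C=C1CCC[C@@](C)([C@@H](CBr)O)[C@H]1C(=O)CC(C)C
F2 | step 8 | 3-methyl-1-{(1S,2R)-2-methyl-6-methylidene-2-[(2S)-oxiran-2-yl]cyclohexyl}butan-1-one | C=C1CCC[C@@](C)([C@H]2CO2)[C@H]1C(=O)CC(C)C
F3 | step 6 | triethyl{[(2R,3R)-3-methyl-3-(pent-4-yn-1-yl)oxiran-2-yl]methoxy}silane | CC[Si](CC)(CC)OC[C@H]1O[C@]1(C)CCCC#C
F4 | step 6 | 2-methyl-9-[(2R,3R)-2-methyl-3-{[(triethylsilyl)oxy]methyl}oxiran-2-yl]non-5-yn-4-one | CC[Si](CC)(CC)OC[C@H]1O[C@]1(C)CCCC#CC(=O)CC(C)C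
F5 | step 6 | (5E)-2-methyl-9-[(2R,3R)-2-methyl-3-{[(triethylsilyl)oxy]methyl}oxiran-2-yl]-6-[(trimethylsilyl)methyl]non-5-en-4-one | CC[Si](CC)(CC)OC[C@H]1O[C@]1(C)CCC/C(C[Si](C)(C)C)=C\C(=O)CC(C)C
F6 | step 6 | (5E)-9-[(2R,3R)-3-(hydroxymethyl)-2-methyloxiran-2-yl]-2-methyl-6-[(trimethylsilyl)methyl]non-5-en-4-one | OC[C@H]1O[C@]1(C)CCC/C(C[Si](C)(C)C)=C\C(=O)CC(C)C
F7 | step 10 | (1R,3R,4R,4aS,8aR)-4-hydroxy-8a-methyl-5-methylidene-3-(propan-2-yl)decahydronaphthalen-1-yl 4-methoxybenzoate | C=C1CCC[C@]2(C)[C@H]1[C@H](O)[C@@H](C(C)C)C[C@H]2OC(=O)c1ccc(OC)cc1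
F8 | step 10 | (1R,3R,4S,4aS,8aR)-4-[(chloroacetyl)oxy]-8a-methyl-5-methylidene-3-(propan-2-yl)decahydronaphthalen-1-yl 4-methoxybenzoate | C=C1CCC[C@]2(C)[C@H]1[C@@H](OC(=O)CCl)[C@@H](C(C)C)C[C@H]2OC(=O)c1ccc(OC)cc1
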